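**Plan**

- Last cuts: the three phenols come from aryl methyl ethers, the CH2 on ring C from a bridge ketone, and aromatic ring C from a cyclohexa-1,4-diene.
- Key cut: with ring C numbered from the oxygen-bearing carbon C1 to the bridge-bearing carbon C4, the bonds C3–C4 and C5–C6 are broken. This opens ring C and the 16-membered ring together and leaves a 2-aryloxybuta-1,3-diene on the ring B oxygen and a terminal ynone on the ring D arm.
- Enabling feature: ring C is a para-phenylene with the ether oxygen on C1 and the benzylic bridge carbon on C4. A diene with oxygen on its C2 and an alkyne with an acyl group give exactly this 1,4-pattern, provided the bridge carbon is a ketone for the time being.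
- Further cuts: the dienyl ether C–O (acrylate ester, then methylenation), the ethano bridge between rings A and B (Wittig, then hydrogenation), and the biaryl bond between rings A and D (Suzuki–Miyaura).
- Forward order: rings A, B and D are bought arenes. Ring D receives its two-carbon arm, is joined to ring A and then to ring B; the diene and the ynone are installed; ring C and the macrocycle form in one step; ring C is then aromatised.
- Stereochemistry: the target has no stereocentre; the one carbinol centre made on the way is racemic and is oxidised away.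

Key step: step 15

Assumption: the target is drawn without stereodescriptors, so the biaryl axis and the macrocycle are taken as conformationally mobile and nothing stereochemical has to be controlled.

**Route**

Step 1
Reactants: 1 2-bromo-3-methoxybenzaldehyde
Product: 2 2-bromo-1-ethenyl-3-methoxybenzene
Conditions: Ph3PCH3Br, KOtBu, THF, 0 °C → rt
Reagents that add atoms: methyltriphenylphosphonium bromide C[P+](c1ccccc1)(c1ccccc1)c1ccccc1.[Br-]
Why: Wittig methylenation of an aromatic aldehyde with the non-stabilised ylide is reliable and leaves the aryl bromide untouched.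

Step 2
Reactants: 2 2-bromo-1-ethenyl-3-methoxybenzene
Product: 4 2-(2-bromo-3-methoxyphenyl)ethan-1-ol, via B-alkyl-9-BBN adduct 3 (not isolated)
Conditions: 9-BBN, THF, 0 °C → rt; then NaOH, H2O2, 0 °C → rt
Reagents that add atoms: 9-borabicyclo[3.3.1]nonane B1C2CCCC1CCC2 (boron present only in 3); hydrogen peroxide OO
Why: Hydroboration–oxidation, in which 9-BBN places boron on the terminal carbon of the styrene with high anti-Markovnikov selectivity and alkaline peroxide then gives the primary alcohol without touching the aryl bromide.

Step 3
Reactants: 4 2-(2-bromo-3-methoxyphenyl)ethan-1-ol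
Product: 5 [2-(2-bromo-3-methoxyphenyl)ethoxy](tert-butyl)dimethylsilane
Conditions: TBSCl, imidazole, DMF, rt
Reagents that add atoms: tert-butyldimethylsilyl chloride CC(C)(C)[Si](C)(C)Cl
Why: Standard silylation of a primary alcohol, giving an ether that withstands the base, ylide, hydrogenation and titanium steps ahead and is later removed by fluoride without acid.

Step 4
Reactants: 6 3-benzyloxy-4-methoxybenzaldehyde (the O-benzyl ether of isovanillin)
Product: 7 (3-benzyloxy-4-methoxyphenyl)methanol
Conditions: NaBH4, MeOH, 0 °C
Reagents that add atoms: none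
Why: Borohydride reduction of an aromatic aldehyde to the benzylic alcohol is chemoselective and clean.

Step 5
Reactants: 7 (3-benzyloxy-4-methoxyphenyl)methanol
Product: 8 [(3-benzyloxy-4-methoxyphenyl)methyl]triphenylphosphonium bromide
Conditions: PPh3·HBr, MeCN, reflux
Reagents that add atoms: triphenylphosphine hydrobromide [Br-].c1ccc(cc1)[PH+](c1ccccc1)c1ccccc1
Why: Phosphonium salt formation by SN1-type substitution, in which the electron-rich benzylic alcohol ionises under the acid and is captured by the phosphine while the benzyl ether stays intact.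

Step 6
Reactants: 5 [2-(2-bromo-3-methoxyphenyl)ethoxy](tert-butyl)dimethylsilane and 9 2-formyl-4-methoxyphenylboronic acid
Product: 10 2'-[2-(tert-butyldimethylsilyloxy)ethyl]-4,6'-dimethoxybiphenyl-2-carbaldehyde (ring A carries CHO and the 4-OMe; ring D carries the silyloxyethyl arm and the 6'-OMe)
Conditions: Pd(OAc)2 (5 mol %), SPhos (10 mol %), K3PO4, toluene/H2O, 90 °C
Reagents that add atoms: none
Why: Suzuki–Miyaura coupling, for which the bulky electron-rich biarylphosphine SPhos is suited to tri-ortho-substituted biaryls and the phosphate base limits protodeboronation of the ortho-formyl boronic acid.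

Step 7
Reactants: 8 [(3-benzyloxy-4-methoxyphenyl)methyl]triphenylphosphonium bromide and 10 the biaryl aldehyde
Product: 12 tert-butyl(2-{2'-[2-(3-benzyloxy-4-methoxyphenyl)ethenyl]-4',6-dimethoxybiphenyl-2-yl}ethoxy)dimethylsilane as an E/Z mixture, via benzylidene phosphorus ylide 11 (not isolated)
Conditions: 8, KOtBu, THF, 0 °C; then 10, 0 °C → rt
Reagents that add atoms: none
Why: Wittig olefination of the biaryl aldehyde with the semi-stabilised benzylic ylide, whose E/Z mixture is of no consequence because the alkene is saturated in the next step.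

Step 8
Reactants: 12 the stilbene (E/Z mixture)
Product: 13 5-(2-{2'-[2-(tert-butyldimethylsilyloxy)ethyl]-4,6'-dimethoxybiphenyl-2-yl}ethyl)-2-methoxyphenol
Conditions: H2 (1 atm), Pd/C, EtOAc, rt
Reagents that add atoms: none
Why: Catalytic hydrogenation saturates the stilbene and hydrogenolyses the benzyl ether in one operation, while the silyl ether and aryl methyl ethers are inert in a non-protic solvent.

Step 9
Reactants: 13 the ring B phenol and 14 acryloyl chloride
Product: 15 5-(2-{2'-[2-(tert-butyldimethylsilyloxy)ethyl]-4,6'-dimethoxybiphenyl-2-yl}ethyl)-2-methoxyphenyl prop-2-enoate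
Conditions: Et3N, BHT (cat.), CH2Cl2, −20 → 0 °C
Reagents that add atoms: none
Why: O-Acylation of a phenol by an acid chloride under amine base, with low temperature and a radical inhibitor suppressing conjugate addition and polymerisation of the acrylate.

Step 10
Reactants: 15 the aryl acrylate
Product: 16 the buta-1,3-dien-2-yl ether of phenol 13 (ring B–O–C(=CH2)–CH=CH2, ring D arm CH2CH2OTBS)
Conditions: Cp2Ti(μ-CH2)(μ-Cl)AlMe2 (Tebbe reagent), pyridine, THF/toluene, −40 °C → rt; aq NaOH quench; basic alumina
Reagents that add atoms: Tebbe reagent C[Al-]1(C)C[Ti](C2C=CC=C2)(C2C=CC=C2)[Cl+]1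
Why: Tebbe methylenation, in which the titanium methylidene adds across the ester carbonyl to an oxatitanacyclobutane that collapses to the enol ether, a reaction known for both aryl esters and α,β-unsaturated esters and run cold enough that the product diene does not add to unreacted acrylate.

Step 11
Reactants: 16 the silyl-protected aryloxydiene
Product: 17 2-[2'-(2-{3-(buta-1,3-dien-2-yloxy)-4-methoxyphenyl}ethyl)-4',6-dimethoxybiphenyl-2-yl]ethan-1-ol
Conditions: Bu4NF, THF, 0 °C → rt
Reagents that add atoms: none
Why: Fluoride-mediated silyl ether cleavage runs under basic, acid-free conditions that the acid-labile dienyl ether tolerates.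

Step 12
Reactants: 17 the primary alcohol
Product: 18 the arylacetaldehyde (ring D arm CH2CHO), used crude
Conditions: Dess–Martin periodinane, NaHCO3, CH2Cl2, 0 °C → rt
Reagents that add atoms: none
Why: Dess–Martin oxidation stops at the aldehyde, and the bicarbonate buffer protects the enol ether diene from the acetic acid released.

Step 13
Reactants: 18 the arylacetaldehyde
Product: 19 the racemic propargylic alcohol (ring D arm CH2CH(OH)C≡CH)
Conditions: HC≡CMgBr, THF, −78 → 0 °C; aq NH4Cl
Reagents that add atoms: ethynylmagnesium bromide C#C[Mg]Br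
Why: 1,2-Addition of an alkynyl Grignard reagent to the aldehyde at low temperature, forming a carbinol centre without control that is erased by the next oxidation.

Step 14
Reactants: 19 the propargylic alcohol
Product: 20 the seco aryloxydiene ynone (ring B–O–C(=CH2)–CH=CH2, ring D arm CH2C(=O)C≡CH), used at once
Conditions: Dess–Martin periodinane, NaHCO3, CH2Cl2, 0 °C
Reagents that add atoms: none
Why: Dess–Martin oxidation of a secondary propargylic alcohol is a standard non-basic route to terminal ynones and avoids conjugate addition to the product.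

Step 15
Reactants: 20 the seco aryloxydiene ynone
Product: 21 the 16-membered macrocycle in which ring C is a cyclohexa-1,4-diene (enol ether oxygen on C1, bridge ketone on C4, CH2 groups at C3 and C6)
Conditions: toluene (0.5 mM, syringe-pump addition), BHT (cat.), 110 °C, degassed
Reagents that add atoms: none
Why: Proposed new method: the electron-rich 2-aryloxybuta-1,3-diene and the electron-poor terminal ynone should combine in a concerted, asynchronous normal-demand [4+2] cycloaddition in which the diene CH2 next to the oxygen-bearing carbon (largest HOMO coefficient) bonds first to the unsubstituted alkyne terminus (largest LUMO coefficient) and the far diene CH2 bonds to the acyl-bearing alkyne carbon. The closest known reaction types are type 2 intramolecular Diels–Alder reactions through long tethers and the intermolecular cycloaddition of 2-oxygenated butadienes to ynones followed by aromatisation, but the closure of a 16-membered cyclophane precursor in this way is without precedent. Ring C closes as a cyclohexa-1,4-diene by the cycloaddition itself (four diene carbons plus two alkyne carbons), and the 16-membered ring closes in the same event in the bridged type 2 mode, because the twelve-atom tether leaves the diene at C2 and ends at the ynone carbonyl, so that ring C becomes a 1,4-bridge of the macrocycle. No stereocentre is formed, as both new sp3 carbons are CH2 groups. The step needs para over meta regiochemistry and ring closure over oligomerisation: the donor oxygen on diene C2 matched with the acyl group on the alkyne supplies the electronic para preference, the tether is long and flexible enough not to override it, and slow addition to 0.5 mM holds back the bimolecular pathway. The puckered, still non-aromatic ring C of 21 tolerates the bend of the cyclophane in the transition state, and the cost of flattening it is paid only later by aromatisation.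

Step 16
Reactants: 21 the macrocyclic cyclohexa-1,4-diene
Product: 22 the macrocyclic aryl benzyl ketone (tri-O-methyl derivative of the target with C=O at the bridge carbon on ring C)
Conditions: DDQ, CH2Cl2, 0 °C → rt
Reagents that add atoms: none
Why: Dehydrogenation of a cyclohexa-1,4-diene by DDQ (hydride abstraction, then proton loss) is fast and driven by aromatisation, turning ring C into the para-phenylene and the enol ether into the diaryl ether.

Step 17
Reactants: 22 the macrocyclic aryl ketone
Product: 24 tri-O-methyl derivative of the target, via macrocyclic benzylic alcohol 23 (not isolated)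
Conditions: Et3SiH, CF3CO2H, CH2Cl2, 0 °C → rt
Reagents that add atoms: none
Why: Ionic hydrogenation, in which the silane reduces the protonated aryl ketone to the benzylic alcohol, which ionises to a cation stabilised by the para-aryloxy group and accepts a second hydride to give the CH2 bridge.

Step 18
Reactants: 24 tri-O-methyl derivative of the target
Product: 25 the target
Conditions: BBr3, CH2Cl2, −78 °C → rt; H2O
Reagents that add atoms: none
Why: Lewis-acid ether cleavage, in which bromide attacks the O-methyl carbon of each boron-complexed aryl methyl ether, while the diaryl ether has no sp3 carbon on oxygen and survives.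

**Compound list**

1 | 2-bromo-3-methoxybenzaldehyde | COc1cccc(C=O)c1Br | starting material
2 | 2-bromo-1-ethenyl-3-methoxybenzene | COc1cccc(C=C)c1Br | intermediate
3 | 9-[2-(2-bromo-3-methoxyphenyl)ethyl]-9-borabicyclo[3.3.1]nonane (not isolated) | COc1cccc(CCB2C3CCCC2CCC3)c1Br | intermediate
4 | 2-(2-bromo-3-methoxyphenyl)ethan-1-ol | COc1cccc(CCO)c1Br | intermediate
5 | [2-(2-bromo-3-methoxyphenyl)ethoxy](tert-butyl)dimethylsilane | COc1cccc(CCO[Si](C)(C)C(C)(C)C)c1Br | intermediate
6 | 3-benzyloxy-4-methoxybenzaldehyde | COc1ccc(C=O)cc1OCc1ccccc1 | starting material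
7 | (3-benzyloxy-4-methoxyphenyl)methanol | COc1ccc(CO)cc1OCc1ccccc1 | intermediate
8 | [(3-benzyloxy-4-methoxyphenyl)methyl]triphenylphosphonium bromide | COc1ccc(C[P+](c2ccccc2)(c2ccccc2)c2ccccc2)cc1OCc1ccccc1.[Br-] | intermediate
9 | 2-formyl-4-methoxyphenylboronic acid | COc1ccc(B(O)O)c(C=O)c1 | starting material
10 | 2'-[2-(tert-butyldimethylsilyloxy)ethyl]-4,6'-dimethoxybiphenyl-2-carbaldehyde | COc1ccc(c(C=O)c1)-c1c(OC)cccc1CCO[Si](C)(C)C(C)(C)C | intermediate
11 | [(3-benzyloxy-4-methoxyphenyl)methylidene]triphenylphosphorane (not isolated) | COc1ccc(C=P(c2ccccc2)(c2ccccc2)c2ccccc2)cc1OCc1ccccc1 | intermediate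
12 | tert-butyl(2-{2'-[2-(3-benzyloxy-4-methoxyphenyl)ethenyl]-4',6-dimethoxybiphenyl-2-yl}ethoxy)dimethylsilane, E/Z mixture | COc1ccc(c(C=Cc2ccc(OC)c(OCc3ccccc3)c2)c1)-c1c(OC)cccc1CCO[Si](C)(C)C(C)(C)C | intermediate
13 | 5-(2-{2'-[2-(tert-butyldimethylsilyloxy)ethyl]-4,6'-dimethoxybiphenyl-2-yl}ethyl)-2-methoxyphenol | COc1ccc(c(CCc2ccc(OC)c(O)c2)c1)-c1c(OC)cccc1CCO[Si](C)(C)C(C)(C)C | intermediate
14 | acryloyl chloride | C=CC(=O)Cl | starting material
15 | prop-2-enoate ester of phenol 13 | COc1ccc(c(CCc2ccc(OC)c(OC(=O)C=C)c2)c1)-c1c(OC)cccc1CCO[Si](C)(C)C(C)(C)C | intermediate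
16 | buta-1,3-dien-2-yl ether of phenol 13 | COc1ccc(c(CCc2ccc(OC)c(OC(=C)C=C)c2)c1)-c1c(OC)cccc1CCO[Si](C)(C)C(C)(C)C | intermediate
17 | 2-[2'-(2-{3-(buta-1,3-dien-2-yloxy)-4-methoxyphenyl}ethyl)-4',6-dimethoxybiphenyl-2-yl]ethan-1-ol | COc1ccc(c(CCc2ccc(OC)c(OC(=C)C=C)c2)c1)-c1c(OC)cccc1CCO | intermediate
18 | 2-[2'-(2-{3-(buta-1,3-dien-2-yloxy)-4-methoxyphenyl}ethyl)-4',6-dimethoxybiphenyl-2-yl]acetaldehyde | COc1ccc(c(CCc2ccc(OC)c(OC(=C)C=C)c2)c1)-c1c(OC)cccc1CC=O | intermediate
19 | 1-[2'-(2-{3-(buta-1,3-dien-2-yloxy)-4-methoxyphenyl}ethyl)-4',6-dimethoxybiphenyl-2-yl]but-3-yn-2-ol, racemic | COc1ccc(c(CCc2ccc(OC)c(OC(=C)C=C)c2)c1)-c1c(OC)cccc1CC(O)C#C | intermediate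
20 | 1-[2'-(2-{3-(buta-1,3-dien-2-yloxy)-4-methoxyphenyl}ethyl)-4',6-dimethoxybiphenyl-2-yl]but-3-yn-2-one | COc1ccc(c(CCc2ccc(OC)c(OC(=C)C=C)c2)c1)-c1c(OC)cccc1CC(=O)C#C | intermediate
21 | macrocycle with ring C as cyclohexa-1,4-diene (O on C1, bridge ketone on C4) | COc1ccc2c(c1)CCc1ccc(OC)c(c1)OC1=CCC(=CC1)C(=O)Cc1cccc(OC)c1-2 | intermediate
22 | macrocyclic aryl benzyl ketone (bridge C=O on ring C, three OMe) | COc1ccc2c(c1)CCc1ccc(OC)c(c1)Oc1ccc(cc1)C(=O)Cc1cccc(OC)c1-2 | intermediate
23 | macrocyclic benzylic alcohol, racemic (not isolated) | COc1ccc2c(c1)CCc1ccc(OC)c(c1)Oc1ccc(cc1)C(O)Cc1cccc(OC)c1-2 | intermediate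
24 | tri-O-methyl derivative of the target | COc1ccc2c(c1)CCc1ccc(OC)c(c1)Oc1ccc(cc1)CCc1cccc(OC)c1-2 | intermediate
25 | target | Oc1ccc2c(c1)CCc1ccc(O)c(c1)Oc1ccc(cc1)CCc1cccc(O)c1-2 | target

**Step count and risks**

Total: 18 steps. Longest linear sequence: 16 steps (from 1 through steps 1–3 and 6–18); the ring B branch (steps 4 and 5) joins at step 7.

Steps most likely to fail:

1. Step 15 (the macrocyclising cycloaddition). Bimolecular cycloaddition and oligomerisation may outrun ring closure, the dienyl ether may decompose at the reaction temperature, or regiocontrol may be lost. The fallback brings ring C in as a ready-made arene and closes the ring by a B-alkyl Suzuki–Miyaura macrocyclisation, a known reaction type. It sets out from phenol 13. Ullmann-type etherification with 1-bromo-4-iodobenzene (CuI, N,N-dimethylglycine, Cs2CO3, dioxane, 90 °C, the iodide reacting selectively) should give the 4-bromophenyl ether F1. Bu4NF in THF then frees the primary alcohol F2, and I2, PPh3 and imidazole convert it into the primary iodide F3. E2 elimination with KOtBu in THF gives the ring D styrene F4. Hydroboration with 9-BBN gives the alkylborane F5, which is added slowly, without isolation, to Pd(dppf)Cl2, AsPh3 and Cs2CO3 in DMF/THF/H2O at high dilution. The route is rejoined at the target's tri-O-methyl derivative 24.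

2. Step 10 (methylenation of the acrylate). The acrylate may polymerise, the titanium reagent may be consumed unproductively, or the dienyl ether may hydrolyse during work-up. The fallback builds the diene by elimination and sets out from phenol 13. Palladium-catalysed opening of 2-vinyloxirane (Pd2(dba)3, racemic trans-1,2-diaminocyclohexane bis(2-diphenylphosphinobenzamide) ligand, CH2Cl2) should give the branched 2-aryloxybut-3-en-1-ol F6. I2, PPh3 and imidazole give the iodide F7. KOtBu in THF at 0 °C then removes the allylic proton next to oxygen in an E2 elimination, and the route is rejoined at diene 16.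

3. Step 14 (formation and handling of the terminal ynone). The free ynone may oligomerise, take up nucleophiles at its terminus, or add to the diene of a second molecule during work-up and concentration. The fallback masks the alkyne terminus with silicon and sets out from aldehyde 18. Addition of LiC≡CSiMe3 (THF, −78 °C) should give the silylated propargylic alcohol F8, and buffered Dess–Martin oxidation the silyl ynone F9, which can be purified and stored. Desilylation with Bu4NF buffered by AcOH (THF, −78 °C), just before the solution is diluted into hot toluene, rejoins the route at ynone 20.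

**Further compounds**

F1 | step 15 | 4-bromophenyl ether of phenol 13 | COc1ccc(c(CCc2ccc(OC)c(Oc3ccc(Br)cc3)c2)c1)-c1c(OC)cccc1CCO[Si](C)(C)C(C)(C)C
F2 | step 15 | desilylated primary alcohol of F1 | COc1ccc(c(CCc2ccc(OC)c(Oc3ccc(Br)cc3)c2)c1)-c1c(OC)cccc1CCO
F3 | step 15 | primary iodide from F2 | COc1ccc(c(CCc2ccc(OC)c(Oc3ccc(Br)cc3)c2)c1)-c1c(OC)cccc1CCI
F4 | step 15 | ring D styrene bearing the 4-bromophenyl ether | COc1ccc(c(CCc2ccc(OC)c(Oc3ccc(Br)cc3)c2)c1)-c1c(OC)cccc1C=C
F5 | step 15 | B-alkyl-9-BBN adduct of F4 | COc1ccc(c(CCc2ccc(OC)c(Oc3ccc(Br)cc3)c2)c1)-c1c(OC)cccc1CCB1C2CCCC1CCC2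
F6 | step 10 | 2-aryloxybut-3-en-1-ol from phenol 13, racemic | COc1ccc(c(CCc2ccc(OC)c(OC(CO)C=C)c2)c1)-c1c(OC)cccc1CCO[Si](C)(C)C(C)(C)C
F7 | step 10 | 1-iodobut-3-en-2-yl aryl ether from F6, racemic | COc1ccc(c(CCc2ccc(OC)c(OC(CI)C=C)c2)c1)-c1c(OC)cccc1CCO[Si](C)(C)C(C)(C)C
F8 | step 14 | C-trimethylsilyl propargylic alcohol from 18, racemic | COc1ccc(c(CCc2ccc(OC)c(OC(=C)C=C)c2)c1)-c1c(OC)cccc1CC(O)C#C[Si](C)(C)C
F9 | step 14 | C-trimethylsilyl ynone | COc1ccc(c(CCc2ccc(OC)c(OC(=C)C=C)c2)c1)-c1c(OC)cccc1CC(=O)C#C[Si](C)(C)C
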